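I had no constants for this flask, just the gamma and delta runs, so I looked for a quantity that needs neither a rate constant nor a clock.

| flask | substrate | partner | remark | time |
|---|---|---|---|---|
| gamma | 0.10 M | 0.15 M | run made earlier |  |
| delta | 0.10 M | 0.22 M | run made earlier |  |
| flask | 0.10 M | 0.300 M |  | 2.5 h |

- gamma (time / h: substrate / %, single product / %): 0.200: 79, 18; 0.500: 63, 25; 1.00: 44, 28; 2.50: 26, 29
- delta (time / h: substrate / %, single product / %): 0.667: 44, 29; 1.33: 24, 24; 2.00: 14, 20; 2.50: 12, 17

(readings scatter by 1.5 percentage points)

- at 2.5 h, what has stopped the reaction, if anything has (it is still moving / the partner has run out first / all of the substrate has reacted / forward and back rates have come level)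
- share of the substrate used up at 2.5 h
- single product at 2.5 h, in percent of the substrate charged
- double product at 2.5 h, in percent of the substrate charged
- tris adduct at 2.5 h, in percent of the substrate charged

- the reaction counts as stopped when no species that holds the substrate changes by six tenths of a point or more over the second half of the time

Gamma at 1.00 h and delta at 0.667 h both read substrate 44%, with single product 28% and 29%: different partner and different times, yet nearly the same point. So I divided the rate of single product by the rate of substrate; if both steps are first order in partner, partner and time cancel. After that point single product barely rose in gamma and fell in delta, so I took it as the peak, where making equals using up. Substrate over the mean of those two single-product readings reads 1.54, with the scatter of the readings in it: I took this reading as κ, the second rate constant over the first, the selectivity factor. With a and m as shares of the substrate charged, the curve is m = (a − a^κ)/(κ − 1).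

But the curve still needs the substrate left. Delta held 12% at 2.50 h, and the flask charges more partner, 0.300 M against 0.22 M, so I expected less substrate there and, past the peak, single product below 15.1%.

The forecast reads it is still moving, with conversion 95%, single product 8%, double product 77% and tris adduct 10%, and of the end it says “Species are still changing over the second half of the time”.

The flask gave: it is still moving, with conversion 95.5%, single product 6.80%, double product 82.1% and tris adduct 6.62%.

    substrate + partner → single product + by-product (k = 0.130 M⁻¹ min⁻¹)
    partner + single product → double product + by-product (k = 0.200 M⁻¹ min⁻¹)
    partner + double product ⇌ tris adduct + by-product (K = 0.140, k = 0.140 M⁻¹ min⁻¹)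

In the flask at 2.50 h, substrate 4.51% over κ times single product 6.80% gives 0.430, and the net making of single product stands at 0.431 of its net using up, less than one, so that flask is past its peak, and the curve at that substrate gives 6.76%. With 0.40 M of substrate instead, the neighbouring flask at the same time keeps substrate 48.0% with partner down to 0.0738% of its charge, the same ratio comes to 1.07, and the curve gives 29.0% where that flask holds single product 29.1%.

(The readings were generated by integration for an exercise.)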